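**Retrosynthetic overview**
1. Target 21 ⇐ protected 3-angelate 20 (one HF step frees the three primary alcohols) ⇐ alcohol 18, whose only free hydroxyl is at C-3.
2. The 13Z-ene-15,16-diol of 18 ⇐ Z-selective Wittig on α-alkoxy ketone 14 (C13=C14). Ketone 14 ⇐ bicyclic C-13 morpholine amide 9 + a hydroxymethyl anion (α-alkoxyalkyllithium): the polarity-reversed C13–C16 bond, key step.
3. Rings A and B of 9 ⇐ one titanocene-mediated radical bicyclization of epoxy-polyene 7 (ring A closes first, then ring B; the exocyclic alkene forms in the same step).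
4. Epoxide 7 ⇐ Sharpless epoxidation (D-tartrate) of the E-allylic alcohol made by SeO2 oxidation of amide 4 ⇐ farnesyl bromide + N-acetylmorpholine enolate.

Assumption: the 1-ethoxyethyl acetal carbon introduced in step 6 is racemic and is carried as an inconsequential epimer mixture until step 11, so it is left undefined in the SMILES.

Numbering: labdane numbering is used for the bicyclic compounds (C-17 exocyclic methylene, C-18 the equatorial oxygenated carbon on C-4, C-19 the axial methyl on C-4, C-20 the methyl on C-10).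

**Step 1**
Reactants: 1 (2E,6E)-farnesyl bromide; 2 N-acetylmorpholine
Product: 4 4-[(4E,8E)-5,9,13-trimethyltetradeca-4,8,12-trienoyl]morpholine, via lithium enolate of N-acetylmorpholine 3 (not isolated)
Conditions: 2, LiN(iPr)2, THF, −78 °C; then 1, −78 → 0 °C
Reagents that add atoms: none
Why: Amide enolate alkylation (SN2 at the primary allylic bromide) attaches the two carbons that become C-12 and C-13 as a robust acyl handle; no stereocentre is formed and the E-alkenes are untouched.

**Step 2**
Reactants: 4 4-[(4E,8E)-5,9,13-trimethyltetradeca-4,8,12-trienoyl]morpholine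
Product: 5 4-[(4E,8E,12E)-14-hydroxy-5,9,13-trimethyltetradeca-4,8,12-trienoyl]morpholine
Conditions: SeO2 (0.3 equiv), t-BuOOH (3 equiv), salicylic acid (0.1 equiv), CH2Cl2, 0 °C → rt; stop at partial conversion and recycle 4
Reagents that add atoms: tert-butyl hydroperoxide, CC(C)(C)OO (oxygen, relayed by catalytic SeO2, O=[Se]=O)
Why: Sharpless–Umbreit allylic oxidation (ene reaction then 2,3-sigmatropic shift) attacks the most electron-rich terminal trisubstituted alkene and hydroxylates only its E-methyl group, which fixes the E-geometry that later places CH2O equatorial at C-4.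

**Step 3**
Reactants: 5 4-[(4E,8E,12E)-14-hydroxy-5,9,13-trimethyltetradeca-4,8,12-trienoyl]morpholine
Product: 6 4-[(4E,8E)-11-[(2R,3R)-3-(hydroxymethyl)-3-methyloxiran-2-yl]-5,9-dimethylundeca-4,8-dienoyl]morpholine
Conditions: Ti(OiPr)4 (0.2 equiv), D-(−)-diethyl tartrate (0.24 equiv), t-BuOOH, 4 Å MS, CH2Cl2, −20 °C
Reagents that add atoms: tert-butyl hydroperoxide, CC(C)(C)OO
Why: Katsuki–Sharpless asymmetric epoxidation with the D-tartrate epoxidizes only the allylic alcohol, on the face that gives the (2R,3R)-epoxy alcohol (E-2-methyl-2-alken-1-ols typically give ≥95% ee), and this sets the absolute configuration of C-3 and through it of the whole ring system.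

**Step 4**
Reactants: 6 the (2R,3R)-epoxy alcohol
Product: 7 4-[(4E,8E)-11-[(2R,3R)-3-[(tert-butyldimethylsilyloxy)methyl]-3-methyloxiran-2-yl]-5,9-dimethylundeca-4,8-dienoyl]morpholine
Conditions: TBSCl, imidazole, DMF, 0 °C → rt
Reagents that add atoms: tert-butyldimethylsilyl chloride, CC(C)(C)[Si](C)(C)Cl
Why: Silylation of the primary alcohol prevents the deoxygenation that free 2,3-epoxy alcohols suffer with titanocene chloride and differentiates the future C-18 oxygen from the C-3 oxygen; stereocentres untouched.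

**Step 5**
Reactants: 7 the silylated (2R,3R)-epoxy polyene amide
Product: 9 (3R,4S,5S,9R,10S)-18-(tert-butyldimethylsilyloxy)-3-hydroxy-14,15,16-trinorlabd-8(17)-en-13-oic acid morpholide, via chlorotitanocene 3-alkoxide 8 (not isolated)
Conditions: (C5H5)2TiCl2 (2.5 equiv), Mn dust (8 equiv), THF, rt (green (C5H5)2TiCl); slow addition of 7; aq. NaH2PO4
Reagents that add atoms: none
Why: Titanocene-mediated reductive epoxide opening and radical polyene bicyclization: trivalent titanium opens the epoxide to the tertiary C-4 radical, which closes rings A and B through a chair–chair array (C-3 oxygen and the larger CH2OTBS equatorial, trans ring fusion, side chain equatorial), so the (3R) carbon dictates C-4, C-5, C-10 and C-9; the C-8 radical is then trapped by a second (C5H5)2TiCl and loses β-hydride to give the exocyclic alkene.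

**Step 6**
Reactants: 10 (tributylstannyl)methanol
Product: 11 tributyl[(1-ethoxyethoxy)methyl]stannane
Conditions: ethyl vinyl ether, pyridinium p-toluenesulfonate (cat.), CH2Cl2, 0 °C → rt
Reagents that add atoms: ethyl vinyl ether, C=COCC
Why: Acid-catalysed acetalization of the alcohol with the vinyl ether gives the stable precursor of the hydroxymethyl anion, carrying a protecting group that falls off under the final mild acid; the new acetal centre is racemic and irrelevant.

**Step 7 (key step)**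
Reactants: 9 the bicyclic hydroxy morpholine amide; 11 tributyl[(1-ethoxyethoxy)methyl]stannane
Product: 14 (3R,4S,5S,9R,10S)-18-(tert-butyldimethylsilyloxy)-16-(1-ethoxyethoxy)-3-hydroxy-14,15-dinorlabd-8(17)-en-13-one, via (1-ethoxyethoxy)methyllithium 12 (not isolated), via dilithium tetrahedral adduct 13 (not isolated)
Conditions: 11 (3.3 equiv), n-BuLi (3.1 equiv), THF, −78 °C, 10 min; then 9, −78 → −40 °C; sat. NH4Cl
Reagents that add atoms: none
Why: Tin–lithium exchange gives an α-alkoxyalkyllithium, a hydroxymethyl anion in which the oxygen-bearing carbon C-16 (normally an electrophile) is the nucleophile, and it acylates on the electrophilic amide carbon C-13 (organolithium acylation of a morpholine amide) to give a stable tetrahedral adduct that cannot over-add and releases the α-alkoxy ketone on work-up; the first equivalent of 12 only deprotonates the 3-OH, and the silyl ether, exocyclic alkene and all stereocentres are untouched.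

**Step 8**
Reactants: 15 (2-hydroxyethyl)triphenylphosphonium bromide
Product: 16 [2-(tert-butyldimethylsilyloxy)ethyl]triphenylphosphonium bromide
Conditions: TBSCl, imidazole, CH2Cl2, rt
Reagents that add atoms: tert-butyldimethylsilyl chloride, CC(C)(C)[Si](C)(C)Cl
Why: Simple silylation of the primary alcohol gives the two-carbon Wittig salt that delivers C-14 and C-15 with the C-15 oxygen already protected.

**Step 9**
Reactants: 14 the α-alkoxy ketone; 16 [2-(tert-butyldimethylsilyloxy)ethyl]triphenylphosphonium bromide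
Product: 18 (3R,4S,5S,9R,10S,13Z)-15,18-bis(tert-butyldimethylsilyloxy)-16-(1-ethoxyethoxy)labda-8(17),13-dien-3-ol, via silyloxyethylidene ylide 17 (not isolated)
Conditions: 16 (3.2 equiv), KN(SiMe3)2 (3.0 equiv), THF, −78 °C; then 14, −78 °C → rt (one equivalent of ylide is consumed by the free 3-OH)
Reagents that add atoms: none
Why: Wittig olefination of an α-alkoxy ketone with a non-stabilized ylide (Still's route to Z-trisubstituted allylic alcohols) places the ylide carbon cis to the alkoxymethyl group, so C-15 and C-16 end up cis and the 13Z geometry is set directly at the diol oxidation level.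

**Step 10**
Reactants: 18 the protected dienol with the free 3-OH
Product: 20 (3R,4S,5S,9R,10S,13Z)-15,18-bis(tert-butyldimethylsilyloxy)-16-(1-ethoxyethoxy)labda-8(17),13-dien-3-yl (2Z)-2-methylbut-2-enoate, via lithium 3-alkoxide 19 (not isolated)
Conditions: LiN(SiMe3)2, THF, −78 °C; angelic anhydride, −78 → 0 °C; aq. NH4Cl
Reagents that add atoms: angelic anhydride, C/C=C(/C)C(=O)OC(=O)/C(C)=C\C
Why: Acylation of the preformed lithium alkoxide with angelic anhydride at low temperature, without a nucleophilic amine catalyst, esterifies the only free (hindered, equatorial) hydroxyl without Z-to-E isomerization to the tiglate; the C-3 configuration is retained.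

**Step 11**
Reactants: 20 the fully protected 3-angelate
Product: 21 (3R,4S,5S,9R,10S,13Z)-15,16,18-trihydroxylabda-8(17),13-dien-3-yl (2Z)-2-methylbut-2-enoate (target, CNP0237954.1)
Conditions: 48% aq. HF, MeCN, 0 °C → rt; NaHCO3 quench to pH 7
Reagents that add atoms: none
Why: Global deprotection in which HF cleaves both primary silyl ethers and hydrolyses the ethoxyethyl acetal, while the hindered conjugated ester and both alkenes survive at 0 °C; the neutral quench avoids 3-O to 18-O acyl migration.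

**Compound list**
1 | (2E,6E)-farnesyl bromide | CC(C)=CCC/C(C)=C/CC/C(C)=C/CBr | starting material
2 | N-acetylmorpholine | CC(=O)N1CCOCC1 | starting material
3 | lithium enolate of N-acetylmorpholine | C=C(O[Li])N1CCOCC1 | intermediate
4 | 4-[(4E,8E)-5,9,13-trimethyltetradeca-4,8,12-trienoyl]morpholine | CC(C)=CCC/C(C)=C/CC/C(C)=C/CCC(=O)N1CCOCC1 | intermediate
5 | 4-[(4E,8E,12E)-14-hydroxy-5,9,13-trimethyltetradeca-4,8,12-trienoyl]morpholine | OC/C(C)=C/CC/C(C)=C/CC/C(C)=C/CCC(=O)N1CCOCC1 | intermediate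
6 | 4-[(4E,8E)-11-[(2R,3R)-3-(hydroxymethyl)-3-methyloxiran-2-yl]-5,9-dimethylundeca-4,8-dienoyl]morpholine | OC[C@@]1(C)O[C@@H]1CC/C(C)=C/CC/C(C)=C/CCC(=O)N1CCOCC1 | intermediate
7 | tert-butyldimethylsilyl ether of 6 | CC(C)(C)[Si](C)(C)OC[C@@]1(C)O[C@@H]1CC/C(C)=C/CC/C(C)=C/CCC(=O)N1CCOCC1 | intermediate
8 | chlorobis(cyclopentadienyl)titanium 3-alkoxide of 9 | C=C1CC[C@H]2[C@@](C)(CC[C@@H](O[Ti](Cl)(C3C=CC=C3)C3C=CC=C3)[C@]2(C)CO[Si](C)(C)C(C)(C)C)[C@@H]1CCC(=O)N1CCOCC1 | intermediate
9 | (3R,4S,5S,9R,10S)-18-(tert-butyldimethylsilyloxy)-3-hydroxy-14,15,16-trinorlabd-8(17)-en-13-oic acid morpholide | C=C1CC[C@H]2[C@@](C)(CC[C@@H](O)[C@]2(C)CO[Si](C)(C)C(C)(C)C)[C@@H]1CCC(=O)N1CCOCC1 | intermediate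
10 | (tributylstannyl)methanol | CCCC[Sn](CCCC)(CCCC)CO | starting material
11 | tributyl[(1-ethoxyethoxy)methyl]stannane | CCCC[Sn](CCCC)(CCCC)COC(C)OCC | intermediate
12 | (1-ethoxyethoxy)methyllithium | [Li]COC(C)OCC | intermediate
13 | dilithium tetrahedral adduct of 12 on the amide carbon of 9 (3-O-lithium, 13-O-lithium) | C=C1CC[C@H]2[C@@](C)(CC[C@@H](O[Li])[C@]2(C)CO[Si](C)(C)C(C)(C)C)[C@@H]1CCC(O[Li])(COC(C)OCC)N1CCOCC1 | intermediate
14 | (3R,4S,5S,9R,10S)-18-(tert-butyldimethylsilyloxy)-16-(1-ethoxyethoxy)-3-hydroxy-14,15-dinorlabd-8(17)-en-13-one | C=C1CC[C@H]2[C@@](C)(CC[C@@H](O)[C@]2(C)CO[Si](C)(C)C(C)(C)C)[C@@H]1CCC(=O)COC(C)OCC | intermediate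
15 | (2-hydroxyethyl)triphenylphosphonium bromide | OCC[P+](c1ccccc1)(c1ccccc1)c1ccccc1.[Br-] | starting material
16 | [2-(tert-butyldimethylsilyloxy)ethyl]triphenylphosphonium bromide | CC(C)(C)[Si](C)(C)OCC[P+](c1ccccc1)(c1ccccc1)c1ccccc1.[Br-] | intermediate
17 | [2-(tert-butyldimethylsilyloxy)ethylidene]triphenylphosphorane | CC(C)(C)[Si](C)(C)OCC=P(c1ccccc1)(c1ccccc1)c1ccccc1 | intermediate
18 | (3R,4S,5S,9R,10S,13Z)-15,18-bis(tert-butyldimethylsilyloxy)-16-(1-ethoxyethoxy)labda-8(17),13-dien-3-ol | C=C1CC[C@H]2[C@@](C)(CC[C@@H](O)[C@]2(C)CO[Si](C)(C)C(C)(C)C)[C@@H]1CC/C(COC(C)OCC)=C/CO[Si](C)(C)C(C)(C)C | intermediate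
19 | lithium 3-alkoxide of 18 | C=C1CC[C@H]2[C@@](C)(CC[C@@H](O[Li])[C@]2(C)CO[Si](C)(C)C(C)(C)C)[C@@H]1CC/C(COC(C)OCC)=C/CO[Si](C)(C)C(C)(C)C | intermediate
20 | 3-angelate of 18 | C=C1CC[C@H]2[C@@](C)(CC[C@@H](OC(=O)/C(C)=C\C)[C@]2(C)CO[Si](C)(C)C(C)(C)C)[C@@H]1CC/C(COC(C)OCC)=C/CO[Si](C)(C)C(C)(C)C | intermediate
21 | (3R,4S,5S,9R,10S,13Z)-15,16,18-trihydroxylabda-8(17),13-dien-3-yl (2Z)-2-methylbut-2-enoate | C=C1CC[C@H]2[C@@](C)(CC[C@@H](OC(=O)/C(C)=C\C)[C@]2(C)CO)[C@@H]1CC/C(=C/CO)CO | target

**Step count**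
Total: 11 steps. Longest linear sequence: 9 steps (1, 2, 3, 4, 5, 7, 9, 10, 11); steps 6 and 8 each make one reagent from a commercial precursor.

**Three steps most likely to fail, with fallbacks**

Step 5 (radical bicyclization: modest yield, and C-4 is set by a conformational preference, not stereospecifically). The fallback sets out from 7 and rejoins the route at 20. Treat 7 with MeAlCl2 in CH2Cl2 at −78 °C, so that the epoxide opens with inversion at C-4 in a concerted cationic bicyclization and C-4 is fixed by the E-epoxide geometry. The C-8 cation is captured by the amide oxygen, and aqueous work-up hydrolyses the cyclic imidate to the tricyclic 8,13-lactone F1. Addition of 12 to F1 (the lactone now serves as the C-13 acyl donor) gives the 8-hydroxy α-alkoxy ketone F2. Wittig reaction of F2 with 17 gives the 8-hydroxy 13Z-alkene F3. LiN(SiMe3)2 and angelic anhydride esterify the secondary C-3 alkoxide in preference to the tertiary one, giving the 8-hydroxy 3-angelate F4. Martin sulfurane then dehydrates the equatorial tertiary C-8 alcohol, where only the C-17 methyl hydrogens can be antiperiplanar, to the exocyclic alkene 20.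

Step 7 (the key acylation: the amide may enolize, or conversion may be poor on the unprotected hydroxy amide). The fallback sets out from 9 and rejoins at 14, with the roles reversed so that C-13 is the nucleophile. (C5H5)2Zr(H)Cl reduces the morpholine amide to the aldehyde F5. A thiazolium-derived N-heterocyclic carbene (iPr2NEt, paraformaldehyde, THF, 60 °C) converts the aldehyde into its Breslow acyl anion, which adds to formaldehyde to give the α-hydroxy ketone F6. Ethyl vinyl ether (1.1 equiv) with pyridinium p-toluenesulfonate at −20 °C acetalizes the primary hydroxyl in preference to the hindered C-3 hydroxyl and gives 14.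

Step 9 (Z-selectivity of the Wittig reaction, or β-elimination of the ylide). The fallback sets out from 14 and rejoins at 21; it fixes the alkene geometry in a ring instead of relying on kinetic selectivity. Lithium ethoxyacetylide adds to the ketone to give the propargylic alcohol F7. Dilute H2SO4 in THF brings about Meyer–Schuster rearrangement, acetal loss and lactonization to the butenolide F8, in which C-15 and C-16 are necessarily cis. iBu2AlH reduces the butenolide to the Z-enediol F9. TBSCl and imidazole silylate the two new primary hydroxyls to give the tris-silyl ether F10 (a C-18 silyl ether lost in the acid step is restored here). LiN(SiMe3)2 and angelic anhydride give the tris-silyl 3-angelate F11, and HF in MeCN removes the three silyl groups to give 21.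

**Further compounds**
F1 | step 5 | (3R,4S,5S,9S,10R)-18-(tert-butyldimethylsilyloxy)-3-hydroxy-14,15,16-trinorlabdan-13,8-olide (lactone oxygen equatorial on C-8, C-17 methyl axial, trans to H-9) | O=C1CC[C@@H]2[C@@](C)(O1)CC[C@H]3[C@@]2(C)CC[C@@H](O)[C@]3(C)CO[Si](C)(C)C(C)(C)C
F2 | step 5 | 8-hydroxy-8,17-dihydro analogue of 14 (open form of the lactol) | C[C@]1(O)CC[C@H]2[C@@](C)(CC[C@@H](O)[C@]2(C)CO[Si](C)(C)C(C)(C)C)[C@@H]1CCC(=O)COC(C)OCC
F3 | step 5 | 8-hydroxy-8,17-dihydro analogue of 18 | C[C@]1(O)CC[C@H]2[C@@](C)(CC[C@@H](O)[C@]2(C)CO[Si](C)(C)C(C)(C)C)[C@@H]1CC/C(COC(C)OCC)=C/CO[Si](C)(C)C(C)(C)C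
F4 | step 5 | 8-hydroxy-8,17-dihydro analogue of 20 | C[C@]1(O)CC[C@H]2[C@@](C)(CC[C@@H](OC(=O)/C(C)=C\C)[C@]2(C)CO[Si](C)(C)C(C)(C)C)[C@@H]1CC/C(COC(C)OCC)=C/CO[Si](C)(C)C(C)(C)C
F5 | step 7 | (3R,4S,5S,9R,10S)-18-(tert-butyldimethylsilyloxy)-3-hydroxy-14,15,16-trinorlabd-8(17)-en-13-al | C=C1CC[C@H]2[C@@](C)(CC[C@@H](O)[C@]2(C)CO[Si](C)(C)C(C)(C)C)[C@@H]1CCC=O
F6 | step 7 | (3R,4S,5S,9R,10S)-18-(tert-butyldimethylsilyloxy)-3,16-dihydroxy-14,15-dinorlabd-8(17)-en-13-one | C=C1CC[C@H]2[C@@](C)(CC[C@@H](O)[C@]2(C)CO[Si](C)(C)C(C)(C)C)[C@@H]1CCC(=O)CO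
F7 | step 9 | 13-(ethoxyethynyl)-13-hydroxy adduct of 14 | C=C1CC[C@H]2[C@@](C)(CC[C@@H](O)[C@]2(C)CO[Si](C)(C)C(C)(C)C)[C@@H]1CCC(O)(C#COCC)COC(C)OCC
F8 | step 9 | (3R,4S,5S,9R,10S)-18-(tert-butyldimethylsilyloxy)-3-hydroxylabda-8(17),13-dien-15,16-olide | C=C1CC[C@H]2[C@@](C)(CC[C@@H](O)[C@]2(C)CO[Si](C)(C)C(C)(C)C)[C@@H]1CCC1=CC(=O)OC1
F9 | step 9 | (3R,4S,5S,9R,10S,13Z)-18-(tert-butyldimethylsilyloxy)labda-8(17),13-diene-3,15,16-triol | C=C1CC[C@H]2[C@@](C)(CC[C@@H](O)[C@]2(C)CO[Si](C)(C)C(C)(C)C)[C@@H]1CC/C(=C/CO)CO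
F10 | step 9 | (3R,4S,5S,9R,10S,13Z)-15,16,18-tris(tert-butyldimethylsilyloxy)labda-8(17),13-dien-3-ol | C=C1CC[C@H]2[C@@](C)(CC[C@@H](O)[C@]2(C)CO[Si](C)(C)C(C)(C)C)[C@@H]1CC/C(=C/CO[Si](C)(C)C(C)(C)C)CO[Si](C)(C)C(C)(C)C
F11 | step 9 | 3-angelate of F10 | C=C1CC[C@H]2[C@@](C)(CC[C@@H](OC(=O)/C(C)=C\C)[C@]2(C)CO[Si](C)(C)C(C)(C)C)[C@@H]1CC/C(=C/CO[Si](C)(C)C(C)(C)C)CO[Si](C)(C)C(C)(C)C
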